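## Structural features

The target 11 is a single cyclohexene ring (C1–C6 in the numbering of its name, alkene C5=C6); atom labels C1–C7 below always mean this numbering. Its quaternary carbinol carbon C1 carries the only side chain, the exocyclic CH2 (C7), which bears one of the two benzoates. C1, C2, C3 and C4 are four contiguous stereocentres: the free hydroxyls on C1, C2 and C4 lie on the β face, the C3 benzoate and C7 on the α face, and the compound is (1S,2S,3R,4S). Five oxygens sit on seven carbons, two acylated and three free, so the difficulty is telling the oxygens apart and setting four neighbouring centres, one quaternary, without a long protecting-group sequence. The fragile elements are the two benzoates, each flanked by free hydroxyls and able to migrate under base, and the tertiary (C1) and secondary (C4) allylic carbinols, which ionise under acid. The decisive pattern is that each benzoate sits on a carbon beside a free carbinol carbon: C7 beside C1, and C3 beside C2 with the two oxygens trans. That is the signature of a C1–C7 spiro-oxirane and a C2–C3 ring oxirane, each opened by benzoate at its less hindered carbon. Because the oxygens on C1, C2 and C4 are all β, both oxirane oxygens and the C4 hydroxyl of that precursor lie on one face, so every hydroxyl is cis to its neighbouring epoxide and epoxide migration is geometrically blocked.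

## Logic of the disconnections

11 is cut at the C7–O and C3–O bonds that hold the two benzoyloxy groups, with the C3 oxygen returned to the β face as part of an oxirane. This leads through 10 to 8 and two equivalents of 9. The cut removes both acyl groups and one stereocentre in a single operation and leaves all five oxygens at their final oxidation level with no protecting group. The forward step must place the nucleophile at C7 and not C1, at C3 and not C2, and must not let the acyl groups wander.

8 is cut at the C1–C7 and C7–O bonds of the spiro-oxirane, which leads to 5 and the one-carbon donor 6 (acting through 7). A methylene added to a ketone is the shortest way to a quaternary carbinol carbon with its CH2–O arm. The gain is the loss of C7 and of the quaternary stereocentre. The forward step must deliver the methylene anti to the ring oxirane, add 1,2 to an enone, and tolerate a free hydroxyl.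

5 is traced to 4 by returning the C1 carbonyl to its dimethyl ketal. The ketal is what distinguishes the two carbonyl positions of a quinone core, so that one is reduced (C4) while the other is held back for the methylenation. The gain is a link to a monoprotected quinone. The forward hydrolysis must spare the oxirane and the allylic alcohol.

4 is cut at the C4–H bond, which leads to 3. This removes one stereocentre and leaves the oxirane as the only stereochemical element. The forward reduction must be 1,2 and must come anti to the oxirane so that the hydroxyl ends cis to it.

3 is cut at the two C–O bonds of its oxirane, which leads to 1 and the oxygen donor 2. Since 1 is achiral and its two alkenes are equivalent, all stereochemistry of the route is traced to one enantioface-selective oxygen transfer. The forward step must be enantioselective and must stop after one epoxidation.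

## Other disconnections considered

Alternative 1: The cut is the C2–O bond, formed in the forward sense by an oxygen tethered to the C1 hydroxyl; this leads back to the achiral para-quinol 4-(benzoyloxymethyl)-4-hydroxycyclohexa-2,5-dien-1-one A1.
- Forward key step: the tertiary hydroxyl of A1 would form a hemiester with phenylboronic acid A2. Under a chiral bifunctional amine–thiourea, the B–OH oxygen would add to one of the two enantiotopic enone β-carbons (C2) and close the cis-fused dioxaborolane A3.
- In favour: C7 with its benzoate and the quaternary carbinol are present from the start, the cis C1/C2 diol is enforced by the five-membered tether, and there is no regiochemical question at C1, C2 or C7. On this point, and probably in the enantiocontrol such tethered oxa-Michael additions can reach, the alternative is the better plan.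
- Against: A3 still has C3 as a methylene and C4 as a ketone. C3 must be oxygenated trans to the C2 oxygen through an enol derivative (Rubottom-type oxidation) and benzoylated, C4 must be reduced from the correct face, and the boronate removed. Enolisation toward C3 puts negative charge β to the C2 oxygen and invites E1cB loss of that oxygen, which would return A1 and erase the stereochemistry.
- Comparison: C3 would be set under substrate control in an enolate oxidation, not by a stereospecific SN2 inversion; the oxidation level at C3 and C4 is adjusted twice; the count is about eight steps against five.

Alternative 2: The cuts are the ring bonds C1–C2 and C3–C4, which divide the carbocycle into 3-hydroxy-2-pyrone A4 (C7, C1, C6, C5, C4 and the oxygen on C4) and (E)-3-oxobut-1-en-1-yl benzoate A5 (C2 and C3).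
- Forward key step: a cinchona-alkaloid base would deprotonate A4 and guide its [4+2] addition to A5 (concerted or as a double Michael sequence). The product is the bridged lactone A6, with the quaternary carbinol, the C3 benzoate and an acetyl group at C2.
- In favour: the ring and three stereocentres are assembled convergently in one catalytic step from two flat partners, the trans C2/C3 relation follows from the alkene geometry of A5, and the C3 benzoate needs no regioselective introduction. In convergence and ring construction it is the better plan.
- Against: the lactone bridge necessarily holds the C4 oxygen and C7 on the same face, whereas 11 has the C4 hydroxyl trans to C7. C4 would therefore have to be inverted after the lactone is opened, at an allylic position prone to SN2′ displacement. The acetyl group must become the C2 hydroxyl by Baeyer–Villiger oxidation in the presence of the alkene, the lactone carbonyl must be reduced to the C7 carbinol beside a benzoate and an acetate, and such bicyclic lactones can lose CO2 by retro-[4+2] on heating.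
- Comparison: setting C1–C3 in one face-selective cycloaddition is attractive, but C4 comes out wrong and three oxidation-level or ester adjustments follow. The count would be nine steps or more against five, whereas the chosen plan keeps every oxygen at its final oxidation level.

Alternative 3: The cuts are the C1–O and C2–O bonds of the cis diol, which lead back through the cyclohexene A8 to shikimic acid A7. To reach A8, the C3 hydroxyl of A7 must be inverted (as benzoate), the carboxyl reduced and benzoylated (C7), C4 silylated and C5 mesylated.
- Forward key step: catalytic OsO4 with an amine N-oxide co-oxidant would dihydroxylate the C1=C2 alkene of A8 anti to the allylic C3 benzoate and give the diol A9. Base-induced elimination of the C5 mesylate toward C6 and desilylation would finish.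
- In favour: the absolute configuration comes from the chiral pool, with C4 carried over from A7 untouched, so no asymmetric catalysis is needed; in that respect it is the better plan. The syn-specific osmylation is the equal of the SN2 opening of the chosen plan as a way to fix relative configuration.
- Against: three secondary hydroxyls must be differentiated, one allylic centre inverted, the oxidation level at C7 changed, and three auxiliary groups put on and removed. The alkene of A8 is electron-poor through two allylic benzoates, and the β-oriented C4 silyl ether stands on the face that must be attacked. The final elimination needs base on a compound with two benzoates beside free hydroxyls.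
- Comparison: ten or more steps against five and a far heavier protecting-group load; the secure C4 and absolute configuration are a real gain but cost many steps.

Key step: step 5

Assumption: one of the pseudoenantiomeric N-benzylcinchonidinium and N-benzylcinchoninium chlorides is taken to favour the (1R,6S) enantiomer of 3; that salt is identified in a first screen and the route is written for it.

## Route

Step 1
Reactants: 1 4,4-dimethoxycyclohexa-2,5-dien-1-one; 2 tert-butyl hydroperoxide
Product: 3 (1R,6S)-5,5-dimethoxy-7-oxabicyclo[4.1.0]hept-3-en-2-one
Conditions: t-BuOOH (1.2 equiv), NaOH (aq), N-benzylcinchonidinium or N-benzylcinchoninium chloride (10 mol %; the pseudoenantiomer that gives (1R,6S)-3), toluene, 0 °C to rt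
Reagents that add atoms: tert-butyl hydroperoxide 2, CC(C)(C)OO
Why: Weitz–Scheffer nucleophilic epoxidation under chiral phase-transfer catalysis, a reaction type already applied to quinone monoketals: the tert-butylperoxide anion, ion-paired with the cinchona-derived cation, adds to an enone β-carbon and the enolate closes on the O–O bond. The two alkenes of 1 are homotopic, so only the enantioface has to be chosen; the chiral cation chooses it and sets both oxirane carbons at once (cis fusion is enforced by the ring), and the limited amount of oxidant should prevent a second epoxidation.

Step 2
Reactants: 3 (1R,6S)-5,5-dimethoxy-7-oxabicyclo[4.1.0]hept-3-en-2-one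
Product: 4 (1S,2S,6S)-5,5-dimethoxy-7-oxabicyclo[4.1.0]hept-3-en-2-ol
Conditions: NaBH4, CeCl3·7H2O, MeOH, −78 °C
Reagents that add atoms: none
Why: Luche 1,2-reduction: CeCl3 activates the carbonyl and the hard methoxyborohydride attacks anti to the adjacent oxirane C–O bond, the sterically and stereoelectronically preferred trajectory for 2,3-epoxycyclohexenones, so the new hydroxyl should be cis to the epoxide (2S). Conjugate reduction, the epoxide and the ketal should not be touched at −78 °C.

Step 3
Reactants: 4 (1S,2S,6S)-5,5-dimethoxy-7-oxabicyclo[4.1.0]hept-3-en-2-ol
Product: 5 (1S,5S,6S)-5-hydroxy-7-oxabicyclo[4.1.0]hept-3-en-2-one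
Conditions: TsOH·H2O (10 mol %), acetone–H2O (10:1), 0 °C to rt
Reagents that add atoms: water, O
Why: Acid-catalysed ketal hydrolysis through the allyl-stabilised methoxy oxocarbenium ion; the oxirane is flanked by two electron-poor carbons and should resist catalytic acid, and no stereocentre is involved. The former ketal carbon becomes the C1 carbonyl (target numbering), flanked by the alkene and the epoxide.

Step 4
Reactants: 5 (1S,5S,6S)-5-hydroxy-7-oxabicyclo[4.1.0]hept-3-en-2-one; 6 trimethylsulfonium iodide
Product: 8 (3S,4S,5S,6S)-4,5-epoxy-1-oxaspiro[2.5]oct-7-en-6-ol, via dimethylsulfonium methylide 7 (not isolated)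
Conditions: Me3S+ I− (2.6 equiv), KN(SiMe3)2 (2.5 equiv), THF, −20 °C; then 5, −78 to 0 °C; NH4Cl (aq)
Reagents that add atoms: trimethylsulfonium iodide 6, C[S+](C)C.[I-] (its CH2 is transferred through ylide 7, C[S+](C)[CH2-])
Why: Corey–Chaykovsky epoxidation: the first equivalent of ylide 7 only deprotonates the C4 hydroxyl, whose alkoxide is cis to the oxirane and inert; the second adds 1,2 to the enone carbonyl from the face anti to the neighbouring oxirane oxygen, as carbon nucleophiles generally do with such epoxy ketones. The betaine oxygen is therefore syn to the ring epoxide, and 3-exo-tet closure with loss of Me2S should fix the spiro centre as S with C7 on the α face.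

Step 5
Reactants: 8 (3S,4S,5S,6S)-4,5-epoxy-1-oxaspiro[2.5]oct-7-en-6-ol; 9 benzoic acid
Product: 11 [(1S,2S,3R,4S)-3-benzoyloxy-1,2,4-trihydroxycyclohex-5-en-1-yl]methyl benzoate, via C7 monobenzoate 10 (not isolated)
Conditions: PhCO2H (4 equiv), PhCO2Cs (1.5 equiv), DMF, 40 °C then 80 °C
Reagents that add atoms: benzoic acid 9, OC(=O)c1ccccc1 (two equivalents, delivered through cesium benzoate, [Cs+].[O-]C(=O)c1ccccc1)
Why: Two consecutive intermolecular SN2 openings of epoxides by benzoate; the closest known reaction type is the carboxylate opening of terminal and cyclohexene epoxides at the less hindered carbon. At 40 °C benzoate attacks the primary carbon C7 of the spiro-oxirane and benzoic acid protonates the tertiary C1 alkoxide to give 10; this removes the allylic epoxide before the mixture is warmed, so neither ionisation at C1 nor SN2′ attack at C5 has a leaving group left. At 80 °C a second benzoate attacks C3 of the ring epoxide from the α face, anti to the departing oxygen, which stays on C2 as the β hydroxyl. No ring is closed. The one new stereocentre, C3, is fixed as R by the stereospecific inversion, that is by the configuration of the epoxide made in step 1; C1, C2 and C4 keep their configuration. The selectivity needed is regiochemical: C7 over C1 is the primary-versus-tertiary contrast, and C3 over C2 rests on C2 being neopentyl-like and screened on its α face by the benzoyloxymethyl group, whereas C3 has only the C4 hydrogen on that face; the flattened ring, held by alkene and oxirane, has no strong trans-diaxial bias to override this. Payne migration cannot start because the hydroxyls at C1, C2 and C4 are all cis to the epoxide oxygens, and the benzoic acid buffer protonates each alkoxide as it forms, which should suppress benzoyl migration; cesium benzoate is regenerated and leaves the step unchanged.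

## Compound list

1 | 4,4-dimethoxycyclohexa-2,5-dien-1-one | COC1(OC)C=CC(=O)C=C1 | starting material
2 | tert-butyl hydroperoxide | CC(C)(C)OO | starting material
3 | (1R,6S)-5,5-dimethoxy-7-oxabicyclo[4.1.0]hept-3-en-2-one | COC1(OC)C=CC(=O)[C@@H]2O[C@H]12 | intermediate
4 | (1S,2S,6S)-5,5-dimethoxy-7-oxabicyclo[4.1.0]hept-3-en-2-ol (hydroxyl cis to the epoxide) | COC1(OC)C=C[C@H](O)[C@@H]2O[C@H]12 | intermediate
5 | (1S,5S,6S)-5-hydroxy-7-oxabicyclo[4.1.0]hept-3-en-2-one | O=C1C=C[C@H](O)[C@@H]2O[C@H]12 | intermediate
6 | trimethylsulfonium iodide | C[S+](C)C.[I-] | starting material
7 | dimethylsulfonium methylide | C[S+](C)[CH2-] | intermediate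
8 | (3S,4S,5S,6S)-4,5-epoxy-1-oxaspiro[2.5]oct-7-en-6-ol (both oxirane oxygens and the hydroxyl on one face) | C2[C@@]1(O2)C=C[C@H](O)[C@@H]3O[C@H]13 | intermediate
9 | benzoic acid | OC(=O)c1ccccc1 | starting material
10 | [(1S,2S,5S,6S)-2,5-dihydroxy-7-oxabicyclo[4.1.0]hept-3-en-2-yl]methyl benzoate | O=C(OC[C@@]1(O)C=C[C@H](O)[C@@H]2O[C@H]12)c1ccccc1 | intermediate
11 | [(1S,2S,3R,4S)-3-benzoyloxy-1,2,4-trihydroxycyclohex-5-en-1-yl]methyl benzoate (1α-benzoyloxymethyl-3α-benzoyloxycyclohex-5-ene-1β,2β,4β-triol) | O=C(OC[C@@]1(O)C=C[C@H](O)[C@@H](OC(=O)c2ccccc2)[C@@H]1O)c1ccccc1 | target

## Step count and risk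

Total step count: 5. Longest linear sequence: 5 steps (1 to 3 to 4 to 5 to 8 to 11).

Least certain steps:

Step 5 (key step). The most likely failure is incomplete regiocontrol or sluggish reaction at the ring epoxide. That epoxide is far less reactive than the spiro-oxirane, both of its carbons carry a β-oxygen, and the preference for C3 rests on sterics alone. The temperature it needs also gives benzoyl groups time to migrate between neighbouring oxygens. The fallback sets out from 8 and returns at 11, with the second opening directed instead of left to sterics. Treatment of 8 with PhCO2H (1.1 equiv) and catalytic PhCO2Cs at 40 °C only should give 10, which is isolated. Its secondary C4 hydroxyl is silylated (t-BuMe2SiCl, imidazole, DMF) to the C4 tert-butyldimethylsilyl ether of 10 F1. With C4 capped, the tertiary C1 hydroxyl is the only one that can bind Ti(OiPr)4, and the titanium-templated opening of this 2,3-epoxy alcohol with PhCO2H in CH2Cl2 should deliver benzoate to the distal carbon C3. This gives the C4 tert-butyldimethylsilyl ether of 11 F2, and HF·pyridine in THF should remove the silyl group under conditions that do not move benzoates, giving 11.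

Step 1. The most likely failure is poor enantiofacial discrimination, because an unsubstituted cyclic enone of fixed Z geometry offers the chiral ion pair little to hold. Enrichment by crystallisation of 4 or 5 would be tried first. The fallback sets out from 1 and returns at 4 by classical resolution. Epoxidation with t-BuOOH and 1,8-diazabicyclo[5.4.0]undec-7-ene in CH2Cl2 should give racemic 5,5-dimethoxy-7-oxabicyclo[4.1.0]hept-3-en-2-one F3. Luche reduction as in step 2 should give the racemic cis epoxy alcohol F4. Esterification with (S)-2-methoxy-2-phenylacetic acid (N,N′-dicyclohexylcarbodiimide, 4-dimethylaminopyridine) should give two diastereomers, the (S)-2-methoxy-2-phenylacetate of 4 F5 and the (S)-2-methoxy-2-phenylacetate of the enantiomer of 4 F6. These are separated by chromatography or crystallisation, and methanolysis of F5 (K2CO3, MeOH) returns 4.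

Step 4. The most likely failure is base-induced decomposition of the γ-hydroxy enone, by isomerisation toward the 1,4-dione or elimination toward arenes, competing with carbonyl addition, since the ylide is a strong base and the substrate is unprotected. Incomplete facial selectivity at C1 is the second concern. The fallback sets out from 5 and returns at 8 with the hydroxyl masked. Silylation (t-BuMe2SiCl, imidazole, DMF) should give the tert-butyldimethylsilyl ether of 5 F6a, written below as F7. Ylide addition as in step 4 with a single equivalent of 7 should give the tert-butyldimethylsilyl ether of 8 F8, where the bulky β silyloxy group also reinforces α attack. Bu4NF buffered with AcOH in THF at 0 °C should return 8; the liberated alkoxide is cis to both epoxides and cannot migrate.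

Step 2. The most likely failure is insufficient facial selectivity of hydride delivery, which would give some of the alcohol trans to the oxirane. The fallback sets out from 3 and returns at 4 by correcting the centre, not by changing the reductant. The trans epimer (1S,2R,6S)-5,5-dimethoxy-7-oxabicyclo[4.1.0]hept-3-en-2-ol F9 is separated and subjected to Mitsunobu inversion (4-nitrobenzoic acid, PPh3, diisopropyl azodicarboxylate, THF) to give the 4-nitrobenzoate of 4 F10. Methanolysis (K2CO3, MeOH) should give 4.

(The silyl ether of 5 is compound F7; the label F6a above is not used.)

## Further compounds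

F1 | step 5 | C4 tert-butyldimethylsilyl ether of 10 | O=C(OC[C@@]1(O)C=C[C@H](O[Si](C)(C)C(C)(C)C)[C@@H]2O[C@H]12)c1ccccc1
F2 | step 5 | C4 tert-butyldimethylsilyl ether of 11 | O=C(OC[C@@]1(O)C=C[C@H](O[Si](C)(C)C(C)(C)C)[C@@H](OC(=O)c2ccccc2)[C@@H]1O)c1ccccc1
F3 | step 1 | racemic 5,5-dimethoxy-7-oxabicyclo[4.1.0]hept-3-en-2-one (one enantiomer drawn) | COC1(OC)C=CC(=O)[C@@H]2O[C@H]12
F4 | step 1 | racemic cis-5,5-dimethoxy-7-oxabicyclo[4.1.0]hept-3-en-2-ol (one enantiomer drawn) | COC1(OC)C=C[C@H](O)[C@@H]2O[C@H]12
F5 | step 1 | (S)-2-methoxy-2-phenylacetate of 4 | COC1(OC)C=C[C@H](OC(=O)[C@@H](OC)c3ccccc3)[C@@H]2O[C@H]12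
F6 | step 1 | (S)-2-methoxy-2-phenylacetate of the enantiomer of 4 | COC1(OC)C=C[C@@H](OC(=O)[C@@H](OC)c3ccccc3)[C@H]2O[C@@H]12
F7 | step 4 | tert-butyldimethylsilyl ether of 5 | O=C1C=C[C@H](O[Si](C)(C)C(C)(C)C)[C@@H]2O[C@H]12
F8 | step 4 | tert-butyldimethylsilyl ether of 8 | C2[C@@]1(O2)C=C[C@H](O[Si](C)(C)C(C)(C)C)[C@@H]3O[C@H]13
F9 | step 2 | (1S,2R,6S)-5,5-dimethoxy-7-oxabicyclo[4.1.0]hept-3-en-2-ol (hydroxyl trans to the epoxide) | COC1(OC)C=C[C@@H](O)[C@@H]2O[C@H]12
F10 | step 2 | 4-nitrobenzoate of 4 | COC1(OC)C=C[C@H](OC(=O)c3ccc(cc3)[N+](=O)[O-])[C@@H]2O[C@H]12
A1 | alternative 1 | 4-(benzoyloxymethyl)-4-hydroxycyclohexa-2,5-dien-1-one | O=C(OCC1(O)C=CC(=O)C=C1)c1ccccc1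
A2 | alternative 1 | phenylboronic acid | OB(O)c1ccccc1
A3 | alternative 1 | cis-fused 2-phenyl-1,3,2-dioxaborolane of the C1/C2 diol enone (C7 benzoate, C4 ketone, C5=C6 alkene) | O=C(OC[C@@]1(OB(c3ccccc3)O2)C=CC(=O)C[C@@H]12)c1ccccc1
A4 | alternative 2 | 3-hydroxy-2H-pyran-2-one | O=c1occcc1O
A5 | alternative 2 | (E)-3-oxobut-1-en-1-yl benzoate | CC(=O)/C=C/OC(=O)c1ccccc1
A6 | alternative 2 | 8-acetyl-4-hydroxy-3-oxo-2-oxabicyclo[2.2.2]oct-5-en-7-yl benzoate | O=C1O[C@@H]2C=C[C@@]1(O)[C@@H](C(C)=O)[C@@H]2OC(=O)c1ccccc1
A7 | alternative 3 | shikimic acid, (3R,4S,5R)-3,4,5-trihydroxycyclohex-1-ene-1-carboxylic acid | O=C(O)C1=C[C@@H](O)[C@@H](O)[C@H](O)C1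
A8 | alternative 3 | (3α-benzoyloxy-5α-methanesulfonyloxy-4β-triethylsilyloxycyclohex-1-en-1-yl)methyl benzoate (target numbering) | O=C(OCC1=C[C@H](OC(=O)c2ccccc2)[C@@H](O[Si](CC)(CC)CC)[C@H](OS(C)(=O)=O)C1)c1ccccc1
A9 | alternative 3 | C1/C2 cis-diol of A8 with C5 mesylate and C4 triethylsilyl ether | O=C(OC[C@@]1(O)C[C@@H](OS(C)(=O)=O)[C@H](O[Si](CC)(CC)CC)[C@@H](OC(=O)c2ccccc2)[C@@H]1O)c1ccccc1
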